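**Strategy**

Ring A (the quinol: C1 carbinol carbon carrying ester carbon C7, C2 OMe, C3 Me, C4 ketone, C5 H, C6 Me) contains a hidden methyl tetronate, O–C1–C2(OMe)=C3(Me)–C4=O, and its C1 and C4 oxygens are para, like the bridgeheads of a 7-oxanorbornadiene. The complete ring B–C–D tridepside is therefore built first and its ring B phenol is esterified with a carboxylated methyl tetronate; silylation gives a 5-silyloxy-2-furoate. With but-2-ynal and a chiral amine salt this furan should form C1–C6 and C4–C5, open its oxygen bridge and so deliver carbocyclic ring A with its single stereocenter in one operation. Decarbonylation and one global desilylation end the route.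

Key step: step 19

**Remarks on the chemistry**

- The target stereocenter C1 is R; this was checked against the SMILES.
- The ester group of the furoate is a spectator in the key step, so the finished ring B–C–D aryl ester is used there. A free ring A quinol acid is a vinylogous β-keto acid that would lose CO2 with aromatisation, and a quaternary acid could hardly acylate the di-ortho-substituted ring B phenol.
- From step 17 on only silicon protecting groups are present, because RhCl(PPh3)3 can isomerise allyl ethers. All acidic hydroxyls are silylated so that nothing protonates the silyl dienol ether.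
- 1 and 7 are assumed to be purchasable; 27 is made fresh and used as a solution.
- The sense of induction in step 19 is set by the catalyst enantiomer, and the one that gives the R product is chosen by trial.

**Route**

Step 1
Reactants: 1 4,5-dimethylresorcinol
Product: 3 2,4-dihydroxy-5,6-dimethylbenzaldehyde, via aryl iminium chloride 2 (not isolated)
Conditions: POCl3, DMF, MeCN, 0 °C → rt; then H2O, 50 °C
Reagents that add atoms: N,N-dimethylformamide, CN(C)C=O; water, O
Why: Vilsmeier–Haack formylation should occur para to one hydroxyl and ortho to the other, since the position between the two hydroxyls is the more crowded one for the chloroiminium ion, and hydrolysis of the iminium salt gives the aldehyde.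

Step 2
Reactants: 3 2,4-dihydroxy-5,6-dimethylbenzaldehyde
Product: 4 3-chloro-2,4-dihydroxy-5,6-dimethylbenzaldehyde
Conditions: SO2Cl2, Et2O, 0 °C → rt
Reagents that add atoms: sulfuryl chloride, O=S(=O)(Cl)Cl
Why: Electrophilic aromatic chlorination can only take place at C3, the single unsubstituted ring carbon, which is activated by both hydroxyls.

Step 3
Reactants: 4 3-chloro-2,4-dihydroxy-5,6-dimethylbenzaldehyde
Product: 5 2,4-bis(allyloxy)-3-chloro-5,6-dimethylbenzaldehyde
Conditions: allyl bromide, K2CO3, DMF, 60 °C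
Reagents that add atoms: allyl bromide, C=CCBr
Why: Williamson ether synthesis on both phenols, the hydrogen-bonded 2-hydroxyl needing the polar solvent and gentle heat.

Step 4
Reactants: 5 2,4-bis(allyloxy)-3-chloro-5,6-dimethylbenzaldehyde
Product: 6 2,4-bis(allyloxy)-3-chloro-5,6-dimethylbenzoic acid
Conditions: NaClO2, NaH2PO4, 2-methyl-2-butene, t-BuOH/H2O, rt
Reagents that add atoms: sodium chlorite, [Na+].[O-]Cl=O
Why: Pinnick oxidation converts the hindered aryl aldehyde to the acid while the trisubstituted alkene scavenges hypochlorous acid faster than the allyl ethers can react.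

Step 5
Reactants: 7 methyl 2,4-dihydroxy-3,6-dimethylbenzoate
Product: 8 methyl 2,4-bis(allyloxy)-3,6-dimethylbenzoate
Conditions: allyl bromide, K2CO3, DMF, 60 °C
Reagents that add atoms: allyl bromide, C=CCBr
Why: Williamson ether synthesis on both phenols of the orsellinate.

Step 6
Reactants: 8 methyl 2,4-bis(allyloxy)-3,6-dimethylbenzoate
Product: 9 2,4-bis(allyloxy)-3,6-dimethylbenzoic acid
Conditions: KOH, DMSO/H2O, 90 °C; then aq. HCl
Reagents that add atoms: potassium hydroxide, [K+].[OH-]
Why: Saponification of a 2,6-disubstituted methyl benzoate needs hot hydroxide in DMSO, conditions under which aryl allyl ethers are stable.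

Step 7
Reactants: 9 2,4-bis(allyloxy)-3,6-dimethylbenzoic acid; 3 2,4-dihydroxy-5,6-dimethylbenzaldehyde
Product: 11 4-formyl-5-hydroxy-2,3-dimethylphenyl 2,4-bis(allyloxy)-3,6-dimethylbenzoate, via ring C acid chloride 10 (not isolated)
Conditions: (COCl)2, DMF (cat.), CH2Cl2, 0 °C → rt; then 3, Et3N, DMAP (cat.), CH2Cl2, 0 °C
Reagents that add atoms: none
Why: Acylation through the acid chloride under nucleophilic catalysis should be selective for the 4-hydroxyl, because the 2-hydroxyl is held in a hydrogen bond to the aldehyde and is much less nucleophilic.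

Step 8
Reactants: 11 4-formyl-5-hydroxy-2,3-dimethylphenyl 2,4-bis(allyloxy)-3,6-dimethylbenzoate
Product: 12 4-formyl-5-methoxy-2,3-dimethylphenyl 2,4-bis(allyloxy)-3,6-dimethylbenzoate
Conditions: MeI, K2CO3, DMF, rt
Reagents that add atoms: iodomethane, CI
Why: Williamson methylation of the remaining phenol, which the shielded 2,6-disubstituted aryl benzoate should tolerate at room temperature.

Step 9
Reactants: 12 4-formyl-5-methoxy-2,3-dimethylphenyl 2,4-bis(allyloxy)-3,6-dimethylbenzoate
Product: 13 4-{[2,4-bis(allyloxy)-3,6-dimethylbenzoyl]oxy}-2-methoxy-5,6-dimethylbenzoic acid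
Conditions: NaClO2, NaH2PO4, 2-methyl-2-butene, t-BuOH/H2O, rt
Reagents that add atoms: sodium chlorite, [Na+].[O-]Cl=O
Why: Pinnick oxidation of the aryl aldehyde under buffered conditions that leave the depside ester and the allyl ethers alone.

Step 10
Reactants: 13 4-{[2,4-bis(allyloxy)-3,6-dimethylbenzoyl]oxy}-2-methoxy-5,6-dimethylbenzoic acid
Product: 14 triisopropylsilyl 4-{[2,4-bis(allyloxy)-3,6-dimethylbenzoyl]oxy}-2-methoxy-5,6-dimethylbenzoate
Conditions: i-Pr3SiCl, Et3N, CH2Cl2, rt
Reagents that add atoms: chlorotriisopropylsilane, CC(C)[Si](Cl)(C(C)C)C(C)C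
Why: O-Silylation of the carboxylate gives a silyl ester shielded at both silicon and the 2,6-disubstituted carbonyl, which is meant to last until the final fluoride step.

Step 11
Reactants: 14 triisopropylsilyl 4-{[2,4-bis(allyloxy)-3,6-dimethylbenzoyl]oxy}-2-methoxy-5,6-dimethylbenzoate
Product: 15 triisopropylsilyl 4-[(2,4-dihydroxy-3,6-dimethylbenzoyl)oxy]-2-methoxy-5,6-dimethylbenzoate
Conditions: Pd(PPh3)4 (cat.), morpholine, THF, rt
Reagents that add atoms: none
Why: Tsuji–Trost deallylation, in which zerovalent palladium ionises the aryl allyl ethers and morpholine captures the allyl fragment, while the hindered benzoate esters resist the amine.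

Step 12
Reactants: 6 2,4-bis(allyloxy)-3-chloro-5,6-dimethylbenzoic acid; 15 ring C–D diol
Product: 17 ring B–C–D tridepside bis(allyl ether), via ring B acid chloride 16 (not isolated)
Conditions: (COCl)2, DMF (cat.), CH2Cl2, 0 °C → rt; then 15, Et3N, DMAP (cat.), CH2Cl2, 0 °C → rt
Reagents that add atoms: none
Why: Acylation through the acid chloride should again pick the free 4-hydroxyl of ring C, the 2-hydroxyl being hydrogen-bonded to its own ester carbonyl.

Step 13
Reactants: 17 ring B–C–D tridepside bis(allyl ether)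
Product: 18 ring B–C–D triol
Conditions: Pd(PPh3)4 (cat.), morpholine, THF, rt
Reagents that add atoms: none
Why: Tsuji–Trost deallylation of both ring B allyl ethers, the aryl chloride being inert to this zerovalent palladium catalyst at room temperature.

Step 14
Reactants: 19 3-methyltetronic acid
Product: 20 4-methoxy-3-methylfuran-2(5H)-one
Conditions: Me2SO4, K2CO3, acetone, reflux
Reagents that add atoms: dimethyl sulfate, COS(=O)(=O)OC
Why: O-Alkylation of the vinylogous acid with a hard methylating agent gives the methyl tetronate.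

Step 15
Reactants: 20 4-methoxy-3-methylfuran-2(5H)-one
Product: 22 3-methoxy-4-methyl-5-oxo-2,5-dihydrofuran-2-carboxylic acid (racemic), via lithium dienolate 21 (not isolated)
Conditions: LiN(i-Pr)2, THF, −78 °C; CO2 (gas), −78 °C → rt; aq. HCl
Reagents that add atoms: carbon dioxide, O=C=O
Why: Deprotonation at C5 gives the 2-oxidofuran dienolate, which is carboxylated at C5, the usual site of attack in metalated 4-alkoxybutenolides.

Step 16
Reactants: 22 3-methoxy-4-methyl-5-oxo-2,5-dihydrofuran-2-carboxylic acid; 18 ring B–C–D triol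
Product: 24 ring B 4-O-(3-methoxy-4-methyl-5-oxo-2,5-dihydrofuran-2-carbonyl) ester of 18 (racemic at the furanone carbon), via butenolide acid chloride 23 (not isolated)
Conditions: (COCl)2, DMF (cat.), CH2Cl2, 0 °C → rt; then 18, Et3N (1.2 equiv), DMAP (cat.), CH2Cl2, −40 → 0 °C
Reagents that add atoms: none
Why: Acylation by the acid chloride (directly or through its ketene) should go to the ring B 4-hydroxyl, the most acidic phenol and the only one not hydrogen-bonded; the furanone stereocenter forms unselectively and is erased in step 17.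

Step 17
Reactants: 24 ring B 4-O-(3-methoxy-4-methyl-5-oxo-2,5-dihydrofuran-2-carbonyl) ester of 18
Product: 25 ring B 4-O-[5-(tert-butyldimethylsilyloxy)-3-methoxy-4-methylfuran-2-carbonyl] ester of 18 with both salicylate hydroxyls as tert-butyldimethylsilyl ethers
Conditions: TBSOTf (3.5 equiv), Et3N (5 equiv), CH2Cl2, −78 → 0 °C; filtration through Et3N-deactivated silica
Reagents that add atoms: tert-butyldimethylsilyl trifluoromethanesulfonate, CC(C)(C)[Si](C)(C)OS(=O)(=O)C(F)(F)F
Why: Soft enolisation with silyl triflate and amine turns the acidic butenolide into the aromatic 2-silyloxyfuran and silylates the two remaining phenols in the same operation.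

Step 18
Reactants: 26 but-2-yn-1-ol
Product: 27 but-2-ynal
Conditions: MnO2, CH2Cl2, rt; filtered and used as a solution
Reagents that add atoms: none
Why: MnO2 oxidation of a propargylic alcohol stops at the aldehyde.

Step 19
Reactants: 25 tris-silylated aryl 5-silyloxy-2-furoate; 27 but-2-ynal
Product: 29 aryl (1R)-1-(tert-butyldimethylsilyloxy)-5-formyl-2-methoxy-3,6-dimethyl-4-oxocyclohexa-2,5-diene-1-carboxylate (aryl as in 25), via oxanorbornadiene silyl ketal 28 (not isolated)
Conditions: 2-[bis(3,5-bis(trifluoromethyl)phenyl)(trimethylsilyloxy)methyl]pyrrolidine (20 mol %, the enantiomer that delivers (1R)-29), PhCO2H (20 mol %), 27 (2 equiv), toluene, −20 °C → rt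
Reagents that add atoms: none
Why: Proposed new method: the amine and 27 form an alkynyl iminium ion, the silyl dienol ether attacks its β-carbon C6 through the ester-bearing furan carbon C1, and the resulting allenamine closes through its central carbon C5 onto the silyloxycarbenium carbon C4, a stepwise net [4+2] whose closest known relatives are Diels–Alder reactions of 2-silyloxyfurans with activated alkynes, amine-catalysed vinylogous Mukaiyama–Michael additions of 5-carboxy-2-silyloxyfurans to enals and iminium–allenamine cascades of ynals. This second bond closes ring A by exo-trig attack of the enamine carbon on the C4 oxocarbenium unit (six-membered through C2–C3, five-membered through the bridge oxygen) and gives the 7-oxanorbornadiene 28, carried as its iminium ion. The strained mixed silyl ketal then collapses: the C4–O bridge bond ionises, silicon passes from the C4 oxygen to the former furan oxygen on C1, C4 becomes the ketone, and hydrolysis of the iminium ion returns the catalyst and leaves the C5 aldehyde. C1 is the only new stereocenter and is fixed in the first C–C bond: the diaryl(silyloxy)methyl arm blocks one face of the E-configured iminium ion, and on the open face the furan is expected to place its small ring oxygen on the nitrogen side and its substituted C2=C3 edge over the iminium C–H, so the hand of the catalyst decides the configuration at C1. The step needs attack through C1 and not C3, and ring closure faster than loss of silicon; the vinylogous silyloxy donation and the C2 methoxy group both activate C1, and the bulky tert-butyldimethylsilyl group in a dry medium free of silyl acceptors should keep the silyloxycarbenium ion alive until C5 has closed.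

Step 20
Reactants: 29 ring A quinol aldehyde
Product: 30 aryl (1R)-1-(tert-butyldimethylsilyloxy)-2-methoxy-3,6-dimethyl-4-oxocyclohexa-2,5-diene-1-carboxylate (aryl as in 25)
Conditions: RhCl(PPh3)3 (1.2 equiv), toluene, 100 °C
Reagents that add atoms: none
Why: Tsuji–Wilkinson decarbonylation (oxidative addition of the formyl C–H to monovalent rhodium, CO de-insertion, C–H reductive elimination) replaces CHO by H at the sp2 carbon, and no allyl group is left that the metal could isomerise.

Step 21
Reactants: 30 silylated tetradepside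
Product: 31 CNP0248758.1 (target)
Conditions: HF·pyridine, pyridine, THF, 0 °C → rt
Reagents that add atoms: none
Why: Fluoride-driven global desilylation cleaves the tertiary silyl ether, both aryl silyl ethers and the silyl ester under acidic conditions that leave the aryl esters and the C1 configuration untouched.

**Compound list**

1 | 4,5-dimethylresorcinol (4,5-dimethylbenzene-1,3-diol) | Cc1cc(O)cc(O)c1C | starting material
2 | N-[(2,4-dihydroxy-5,6-dimethylphenyl)methylidene]-N-methylmethanaminium chloride | C[N+](C)=Cc1c(O)cc(O)c(C)c1C.[Cl-] | intermediate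
3 | 2,4-dihydroxy-5,6-dimethylbenzaldehyde | O=Cc1c(O)cc(O)c(C)c1C | intermediate
4 | 3-chloro-2,4-dihydroxy-5,6-dimethylbenzaldehyde | O=Cc1c(O)c(Cl)c(O)c(C)c1C | intermediate
5 | 2,4-bis(allyloxy)-3-chloro-5,6-dimethylbenzaldehyde | O=Cc1c(OCC=C)c(Cl)c(OCC=C)c(C)c1C | intermediate
6 | 2,4-bis(allyloxy)-3-chloro-5,6-dimethylbenzoic acid (ring B acid) | OC(=O)c1c(OCC=C)c(Cl)c(OCC=C)c(C)c1C | intermediate
7 | methyl 2,4-dihydroxy-3,6-dimethylbenzoate | COC(=O)c1c(C)cc(O)c(C)c1O | starting material
8 | methyl 2,4-bis(allyloxy)-3,6-dimethylbenzoate | COC(=O)c1c(C)cc(OCC=C)c(C)c1OCC=C | intermediate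
9 | 2,4-bis(allyloxy)-3,6-dimethylbenzoic acid (ring C acid) | OC(=O)c1c(C)cc(OCC=C)c(C)c1OCC=C | intermediate
10 | 2,4-bis(allyloxy)-3,6-dimethylbenzoyl chloride | ClC(=O)c1c(C)cc(OCC=C)c(C)c1OCC=C | intermediate
11 | 4-formyl-5-hydroxy-2,3-dimethylphenyl 2,4-bis(allyloxy)-3,6-dimethylbenzoate | C=CCOc1cc(C)c(C(=O)Oc2cc(O)c(C=O)c(C)c2C)c(OCC=C)c1C | intermediate
12 | 4-formyl-5-methoxy-2,3-dimethylphenyl 2,4-bis(allyloxy)-3,6-dimethylbenzoate | C=CCOc1cc(C)c(C(=O)Oc2cc(OC)c(C=O)c(C)c2C)c(OCC=C)c1C | intermediate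
13 | 4-{[2,4-bis(allyloxy)-3,6-dimethylbenzoyl]oxy}-2-methoxy-5,6-dimethylbenzoic acid | C=CCOc1cc(C)c(C(=O)Oc2cc(OC)c(C(=O)O)c(C)c2C)c(OCC=C)c1C | intermediate
14 | triisopropylsilyl 4-{[2,4-bis(allyloxy)-3,6-dimethylbenzoyl]oxy}-2-methoxy-5,6-dimethylbenzoate | C=CCOc1cc(C)c(C(=O)Oc2cc(OC)c(C(=O)O[Si](C(C)C)(C(C)C)C(C)C)c(C)c2C)c(OCC=C)c1C | intermediate
15 | triisopropylsilyl 4-[(2,4-dihydroxy-3,6-dimethylbenzoyl)oxy]-2-methoxy-5,6-dimethylbenzoate (ring C–D diol) | Oc1cc(C)c(C(=O)Oc2cc(OC)c(C(=O)O[Si](C(C)C)(C(C)C)C(C)C)c(C)c2C)c(O)c1C | intermediate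
16 | 2,4-bis(allyloxy)-3-chloro-5,6-dimethylbenzoyl chloride | ClC(=O)c1c(OCC=C)c(Cl)c(OCC=C)c(C)c1C | intermediate
17 | ring B–C–D tridepside bis(allyl ether): 15 acylated on the ring C 4-oxygen with the 2,4-bis(allyloxy)-3-chloro-5,6-dimethylbenzoyl group | C=CCOc1c(C)c(C)c(C(=O)Oc2cc(C)c(C(=O)Oc3cc(OC)c(C(=O)O[Si](C(C)C)(C(C)C)C(C)C)c(C)c3C)c(O)c2C)c(OCC=C)c1Cl | intermediate
18 | ring B–C–D triol: 15 acylated on the ring C 4-oxygen with the 3-chloro-2,4-dihydroxy-5,6-dimethylbenzoyl group | Oc1c(C)c(C)c(C(=O)Oc2cc(C)c(C(=O)Oc3cc(OC)c(C(=O)O[Si](C(C)C)(C(C)C)C(C)C)c(C)c3C)c(O)c2C)c(O)c1Cl | intermediate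
19 | 3-methyltetronic acid (4-hydroxy-3-methylfuran-2(5H)-one) | CC1=C(O)COC1=O | starting material
20 | 4-methoxy-3-methylfuran-2(5H)-one | COC1=C(C)C(=O)OC1 | intermediate
21 | lithium 4-methoxy-3-methylfuran-2-olate | [Li+].COc1coc([O-])c1C | intermediate
22 | 3-methoxy-4-methyl-5-oxo-2,5-dihydrofuran-2-carboxylic acid (racemic) | COC1=C(C)C(=O)OC1C(=O)O | intermediate
23 | 3-methoxy-4-methyl-5-oxo-2,5-dihydrofuran-2-carbonyl chloride (racemic) | COC1=C(C)C(=O)OC1C(Cl)=O | intermediate
24 | ring B 4-O-(3-methoxy-4-methyl-5-oxo-2,5-dihydrofuran-2-carbonyl) ester of 18, racemic at the furanone carbon | COC1=C(C)C(=O)OC1C(=O)Oc2c(C)c(C)c(C(=O)Oc3cc(C)c(C(=O)Oc4cc(OC)c(C(=O)O[Si](C(C)C)(C(C)C)C(C)C)c(C)c4C)c(O)c3C)c(O)c2Cl | intermediate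
25 | ring B 4-O-[5-(tert-butyldimethylsilyloxy)-3-methoxy-4-methylfuran-2-carbonyl] ester of 18, ring B 2-O and ring C 2-O as tert-butyldimethylsilyl ethers (precursor of the key step) | COc1c(C)c(O[Si](C)(C)C(C)(C)C)oc1C(=O)Oc2c(C)c(C)c(C(=O)Oc3cc(C)c(C(=O)Oc4cc(OC)c(C(=O)O[Si](C(C)C)(C(C)C)C(C)C)c(C)c4C)c(O[Si](C)(C)C(C)(C)C)c3C)c(O[Si](C)(C)C(C)(C)C)c2Cl | intermediate
26 | but-2-yn-1-ol | CC#CCO | starting material
27 | but-2-ynal | CC#CC=O | intermediate
28 | aryl (1R,4S)-4-(tert-butyldimethylsilyloxy)-5-formyl-2-methoxy-3,6-dimethyl-7-oxabicyclo[2.2.1]hepta-2,5-diene-1-carboxylate (aryl as in 25); present in the flask as the iminium ion of the catalyst, drawn at the aldehyde level | COC1=C(C)[C@@]2(O[Si](C)(C)C(C)(C)C)O[C@]1(C(=O)Oc3c(C)c(C)c(C(=O)Oc4cc(C)c(C(=O)Oc5cc(OC)c(C(=O)O[Si](C(C)C)(C(C)C)C(C)C)c(C)c5C)c(O[Si](C)(C)C(C)(C)C)c4C)c(O[Si](C)(C)C(C)(C)C)c3Cl)C(C)=C2C=O | intermediate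
29 | aryl (1R)-1-(tert-butyldimethylsilyloxy)-5-formyl-2-methoxy-3,6-dimethyl-4-oxocyclohexa-2,5-diene-1-carboxylate (aryl as in 25; product of the key step) | COC1=C(C)C(=O)C(C=O)=C(C)[C@]1(O[Si](C)(C)C(C)(C)C)C(=O)Oc2c(C)c(C)c(C(=O)Oc3cc(C)c(C(=O)Oc4cc(OC)c(C(=O)O[Si](C(C)C)(C(C)C)C(C)C)c(C)c4C)c(O[Si](C)(C)C(C)(C)C)c3C)c(O[Si](C)(C)C(C)(C)C)c2Cl | intermediate
30 | aryl (1R)-1-(tert-butyldimethylsilyloxy)-2-methoxy-3,6-dimethyl-4-oxocyclohexa-2,5-diene-1-carboxylate (aryl as in 25) | COC1=C(C)C(=O)C=C(C)[C@]1(O[Si](C)(C)C(C)(C)C)C(=O)Oc2c(C)c(C)c(C(=O)Oc3cc(C)c(C(=O)Oc4cc(OC)c(C(=O)O[Si](C(C)C)(C(C)C)C(C)C)c(C)c4C)c(O[Si](C)(C)C(C)(C)C)c3C)c(O[Si](C)(C)C(C)(C)C)c2Cl | intermediate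
31 | CNP0248758.1, (R)-configured at ring A C1 | COC1=C(C)C(=O)C=C(C)[C@]1(O)C(=O)Oc1c(C)c(C)c(C(=O)Oc2cc(C)c(C(=O)Oc3cc(OC)c(C(=O)O)c(C)c3C)c(O)c2C)c(O)c1Cl | target

**Count**

Total step count: 21.
Longest linear sequence: 14 steps (7 → 8 → 9 → 11 → 12 → 13 → 14 → 15 → 17 → 18 → 24 → 25 → 29 → 30 → 31).

**Steps most likely to fail**

1. Step 19 (the proposed new method). Silicon may be transferred to an outside acceptor after the first C–C bond, so that the sequence stops at the open conjugate-addition stage and ring A never closes. The two furan orientations on the open face of the iminium ion may also be poorly distinguished, which would lower the enantiomeric purity. Fallback with known chemistry, setting out from 25 and 27: an uncatalysed Diels–Alder reaction (27 in excess, toluene, 80 °C, sealed vessel) should give the racemic oxanorbornadiene silyl ketal F1, which opens in the same way to the racemic quinol aldehyde F2. Preparative chromatography on a chiral stationary phase (amylose tris(3,5-dimethylphenylcarbamate)) would then separate the R enantiomer, and the route is rejoined at 29.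

2. Step 20. Oxidative addition at the hindered formyl group flanked by the ketone may be slow, or a ketone-chelated acyl rhodium species may fail to extrude CO below a temperature that the quinol ester tolerates. Fallback, setting out from 29:
 - Conjugate reduction of the doubly activated C5=C6 bond with diethyl 2,6-dimethyl-1,4-dihydropyridine-3,5-dicarboxylate (CH2Cl2, rt) should give the saturated formyl ketone F3, with C5 and C6 as mixtures.
 - PhSeCl and pyridine (CH2Cl2, 0 °C) would selenenylate C5 to the α-formyl α-phenylselanyl ketone F4.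
 - The now non-enolisable formyl group of F4 is lost on aqueous NaHCO3 work-up to leave the α-phenylselanyl ketone F5.
 - H2O2 (CH2Cl2, 0 °C → rt) oxidises F5 to the selenoxide F6, which eliminates syn toward the only β-hydrogen at C6 and returns the route at 30.

3. Step 16. The enolisable acid chloride may be consumed through its ketene (oligomerisation, O-acylation of the product enolate) before the di-ortho-substituted phenol is acylated. Fallback, setting out from 22 and 18 and bypassing 24:
 - TBSOTf (2.2 equiv) and Et3N convert 22 into the bis-silyl furoate F7.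
 - (COCl)2 with catalytic DMF (CH2Cl2, 0 °C) exchanges the silyl ester for the non-enolisable silyloxyfuroyl chloride F8.
 - F8 acylates 18 (Et3N, DMAP, CH2Cl2, 0 °C) to the furoyl ester diol F9.
 - TBSOTf and 2,6-lutidine silylate the two salicylate hydroxyls of F9, and the route is rejoined at 25.

**Further compounds**

F1 | step 19 | racemic oxanorbornadiene silyl ketal (racemic 28) | COC1=C(C)C2(O[Si](C)(C)C(C)(C)C)OC1(C(=O)Oc3c(C)c(C)c(C(=O)Oc4cc(C)c(C(=O)Oc5cc(OC)c(C(=O)O[Si](C(C)C)(C(C)C)C(C)C)c(C)c5C)c(O[Si](C)(C)C(C)(C)C)c4C)c(O[Si](C)(C)C(C)(C)C)c3Cl)C(C)=C2C=O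
F2 | step 19 | racemic quinol aldehyde (racemic 29) | COC1=C(C)C(=O)C(C=O)=C(C)C1(O[Si](C)(C)C(C)(C)C)C(=O)Oc2c(C)c(C)c(C(=O)Oc3cc(C)c(C(=O)Oc4cc(OC)c(C(=O)O[Si](C(C)C)(C(C)C)C(C)C)c(C)c4C)c(O[Si](C)(C)C(C)(C)C)c3C)c(O[Si](C)(C)C(C)(C)C)c2Cl
F3 | step 20 | saturated formyl ketone: 5,6-dihydro derivative of 29, C1 R, C5 and C6 unassigned | COC1=C(C)C(=O)C(C=O)C(C)[C@]1(O[Si](C)(C)C(C)(C)C)C(=O)Oc2c(C)c(C)c(C(=O)Oc3cc(C)c(C(=O)Oc4cc(OC)c(C(=O)O[Si](C(C)C)(C(C)C)C(C)C)c(C)c4C)c(O[Si](C)(C)C(C)(C)C)c3C)c(O[Si](C)(C)C(C)(C)C)c2Cl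
F4 | step 20 | α-formyl α-phenylselanyl ketone: F3 with SePh on C5 | COC1=C(C)C(=O)C(C=O)([Se]c5ccccc5)C(C)[C@]1(O[Si](C)(C)C(C)(C)C)C(=O)Oc2c(C)c(C)c(C(=O)Oc3cc(C)c(C(=O)Oc4cc(OC)c(C(=O)O[Si](C(C)C)(C(C)C)C(C)C)c(C)c4C)c(O[Si](C)(C)C(C)(C)C)c3C)c(O[Si](C)(C)C(C)(C)C)c2Cl
F5 | step 20 | α-phenylselanyl ketone: 5-phenylselanyl-5,6-dihydro derivative of 30 | COC1=C(C)C(=O)C([Se]c5ccccc5)C(C)[C@]1(O[Si](C)(C)C(C)(C)C)C(=O)Oc2c(C)c(C)c(C(=O)Oc3cc(C)c(C(=O)Oc4cc(OC)c(C(=O)O[Si](C(C)C)(C(C)C)C(C)C)c(C)c4C)c(O[Si](C)(C)C(C)(C)C)c3C)c(O[Si](C)(C)C(C)(C)C)c2Cl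
F6 | step 20 | selenoxide of F5 | COC1=C(C)C(=O)C([Se](=O)c5ccccc5)C(C)[C@]1(O[Si](C)(C)C(C)(C)C)C(=O)Oc2c(C)c(C)c(C(=O)Oc3cc(C)c(C(=O)Oc4cc(OC)c(C(=O)O[Si](C(C)C)(C(C)C)C(C)C)c(C)c4C)c(O[Si](C)(C)C(C)(C)C)c3C)c(O[Si](C)(C)C(C)(C)C)c2Cl
F7 | step 16 | tert-butyldimethylsilyl 5-(tert-butyldimethylsilyloxy)-3-methoxy-4-methylfuran-2-carboxylate | COc1c(C)c(O[Si](C)(C)C(C)(C)C)oc1C(=O)O[Si](C)(C)C(C)(C)C
F8 | step 16 | 5-(tert-butyldimethylsilyloxy)-3-methoxy-4-methylfuran-2-carbonyl chloride | COc1c(C)c(O[Si](C)(C)C(C)(C)C)oc1C(Cl)=O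
F9 | step 16 | ring B 4-O-[5-(tert-butyldimethylsilyloxy)-3-methoxy-4-methylfuran-2-carbonyl] ester of 18 with both salicylate hydroxyls free | COc1c(C)c(O[Si](C)(C)C(C)(C)C)oc1C(=O)Oc2c(C)c(C)c(C(=O)Oc3cc(C)c(C(=O)Oc4cc(OC)c(C(=O)O[Si](C(C)C)(C(C)C)C(C)C)c(C)c4C)c(O)c3C)c(O)c2Cl
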